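**Plan**

- Numbering (guaiane): five-membered ring C1–C2–C3–C4–C5, seven-membered ring C1–C10–C9–C8–C7–C6–C5; β is the face of H5, the isopropyl group and the C8 and C10 oxygens. The retrosynthesis cuts the C8–O ester bond and the two epoxide C–O bonds (back to a C3=C4 olefin), takes C10–OH back to a C9=C10 enone of a C8 ketone, and the C4 methyl group back to a C4 ketone.
- Enabling feature: ring atoms C1, C10, C9, C8, C7, C6 carry side chain, CH3, H, O, i-Pr, H in the same order as the benzene ring of thymol methyl ether substituted para to oxygen. The seventh ring atom, the fusion carbon C5, sits between C1, C6 and the carbonyl carbon C4, so cutting C5–C1 and C5–C6 leaves an aryl-tethered diazoketone with C5 as carbene carbon.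
- Forward: thymol supplies six ring carbons with all three seven-ring substituents; C2, C3, C4 and C5 are attached to C1 as a diazoketone; one step then closes the five-membered ring (C5–C1) and expands the benzene ring to the seven-membered ring (C5–C6 formed, C1–C6 opened).
- Stereochemistry: C5 comes from the chiral copper catalyst. Methylcerium addition anti to C6 gives a 4α-hydroxyl that directs hydrogen to C1 and C7. C8 is set by hydride attack anti to isopropyl, C10 by C8–OH-directed epoxidation and hydride opening, and C3/C4 by a reagent-controlled Shi epoxidation.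

Key step: step 6

Assumption: the (S,S) antipode of the bis(oxazoline) ligand is taken to give the 8aS azulenone; the sense of induction is checked on the first run and the ligand antipode exchanged if necessary.

**Route**

Step 1
Reactants: 1 thymol
Product: 2 thymol methyl ether (2-methoxy-4-methyl-1-(propan-2-yl)benzene)
Conditions: MeI, K2CO3, acetone, reflux
Reagents that add atoms: iodomethane, CI
Why: Williamson ether synthesis on a phenol; the methyl ether later becomes the enol ether that masks the C8 ketone.

Step 2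
Reactants: 2 thymol methyl ether
Product: 3 5-isopropyl-4-methoxy-2-methylbenzaldehyde
Conditions: Cl2CHOMe, TiCl4, CH2Cl2, 0 °C; then H2O
Reagents that add atoms: dichloromethyl methyl ether, COC(Cl)Cl; water, O
Why: Rieche formylation (electrophilic aromatic substitution), which should go para to the methoxy group because the only free ortho position is wedged between OMe and CH3; the formyl carbon becomes C2.

Step 3
Reactants: 3 5-isopropyl-4-methoxy-2-methylbenzaldehyde; 4 malonic acid
Product: 5 (E)-3-(5-isopropyl-4-methoxy-2-methylphenyl)prop-2-enoic acid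
Conditions: pyridine, piperidine (cat.), 100 °C
Reagents that add atoms: none
Why: Knoevenagel condensation in the Doebner modification, in which condensation and decarboxylation give the (E)-cinnamic acid and add C3 and C4.

Step 4
Reactants: 5 (E)-3-(5-isopropyl-4-methoxy-2-methylphenyl)prop-2-enoic acid
Product: 6 3-(5-isopropyl-4-methoxy-2-methylphenyl)propanoic acid
Conditions: H2 (1 atm), 10% Pd/C, EtOAc, rt
Reagents that add atoms: none
Why: heterogeneous catalytic hydrogenation of the conjugated C=C bond, which leaves the arene and the acid untouched.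

Step 5
Reactants: 6 3-(5-isopropyl-4-methoxy-2-methylphenyl)propanoic acid; 7 (trimethylsilyl)diazomethane
Product: 9 1-diazo-4-(5-isopropyl-4-methoxy-2-methylphenyl)butan-2-one, via acid chloride 8 (not isolated)
Conditions: (COCl)2, DMF (cat.), CH2Cl2, 0 °C to rt, evaporation; then 7, MeCN/THF, 0 °C
Reagents that add atoms: oxalyl chloride, O=C(Cl)C(=O)Cl (supplies the chlorine of 8 only)
Why: acid chloride formation followed by C-acylation of the silyl diazomethane (first half of an Arndt–Eistert sequence), the silyl group being lost to chloride, which places the future C5 as the diazo carbon.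

Step 6
Reactants: 9 1-diazo-4-(5-isopropyl-4-methoxy-2-methylphenyl)butan-2-one
Product: 11 (8aS)-7-isopropyl-6-methoxy-4-methyl-3,8a-dihydroazulen-1(2H)-one, via norcaradiene 10 (not isolated)
Conditions: CuCl (5 mol %), NaB[3,5-(CF3)2C6H3]4 (6 mol %), (S,S)-t-Bu-box (6 mol %), CH2Cl2, 40 °C, slow addition of 9; cold filtration through neutral alumina
Reagents that add atoms: none
Why: The cationic copper carbene formed from 9 by loss of N2 adds to the arene π-bond C1–C6, forming C5–C1 and C5–C6 and closing the five-membered ring as the cyclopropane-fused norcaradiene 10, whose shared bond C1–C6 then opens in a thermal disrotatory six-electron electrocyclic reaction to give the cycloheptatriene ring of 11. This is the intramolecular Buchner reaction of 1-diazo-4-arylbutan-2-ones, known with achiral divalent rhodium carboxylates and with chiral monovalent copper bis(oxazoline) catalysts. The five-membered ring closes by intramolecular [2+1] cycloaddition through the two-carbon tether (carbene carbon to ipso carbon), and the seven-membered ring arises by electrocyclic ring expansion of the benzene ring. The only new stereocentre, C5 (C8a of the azulenone), is set by the chiral ligand on copper, which decides the arene face that the carbene carbon approaches. The step needs addition across the unsubstituted ortho bond C1–C6 and not across C1–C10, which the methyl group on C10 secures by blocking that bond, and it needs cyclopropanation to outrun aromatic C–H insertion, which the electron-rich anisole ring and the non-coordinating counter-ion favour. Because C5–H of 11 is α to the ketone and doubly allylic, 11 is kept cold and used at once.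

Step 7
Reactants: 11 (8aS)-7-isopropyl-6-methoxy-4-methyl-3,8a-dihydroazulen-1(2H)-one
Product: 12 (1R,8aS)-7-isopropyl-6-methoxy-1,4-dimethyl-1,2,3,8a-tetrahydroazulen-1-ol
Conditions: MeLi, CeCl3, THF, −78 °C; then H2O
Reagents that add atoms: methyllithium, [Li]C
Why: 1,2-addition of a weakly basic organocerium reagent to an easily enolised ketone, which removes the carbonyl that makes C5–H acidic and installs the C4 methyl group; the reagent should approach C4 on the face of H5, anti to the C6 arm of the seven-membered ring, giving the hydroxyl cis to C6 (4α-OH).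

Step 8
Reactants: 12 (1R,8aS)-7-isopropyl-6-methoxy-1,4-dimethyl-1,2,3,8a-tetrahydroazulen-1-ol
Product: 13 (1R,8aS)-1-hydroxy-7-isopropyl-1,4-dimethyl-2,3,5,8a-tetrahydroazulen-6(1H)-one
Conditions: (CO2H)2 (0.2 equiv), THF/H2O, 0 °C to rt
Reagents that add atoms: water, O
Why: hydrolysis of a dienol methyl ether under weakly acidic conditions, where kinetic protonation at C9 (as in the oxalic acid hydrolysis of Birch-type dienol ethers) should give the C8 ketone conjugated with C6=C7 while the tetrasubstituted C1=C10 bond stays out of conjugation and C5 is untouched.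

Step 9
Reactants: 13 (1R,8aS)-1-hydroxy-7-isopropyl-1,4-dimethyl-2,3,5,8a-tetrahydroazulen-6(1H)-one
Product: 14 (1R,3aS,4S,7R,8aS)-1-hydroxy-7-isopropyl-1,4-dimethyloctahydroazulen-6(1H)-one
Conditions: H2 (1–5 bar), [Ir(cod)(PCy3)(py)]PF6 (10 mol %), CH2Cl2, rt
Reagents that add atoms: none
Why: hydroxyl-directed homogeneous hydrogenation, in which the tertiary 4α-hydroxyl, homoallylic to both C6=C7 and C1=C10, binds the cationic iridium centre (as with terpinen-4-ol) and should deliver hydrogen to the α face of both olefins, setting H1 α (trans ring fusion), H7 α (7β-isopropyl) and a temporary C10 centre; this catalyst also reduces tetrasubstituted olefins.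

Step 10
Reactants: 14 (1R,3aS,4S,7R,8aS)-1-hydroxy-7-isopropyl-1,4-dimethyloctahydroazulen-6(1H)-one
Product: 15 (3aS,4S,7R,8aS)-7-isopropyl-1,4-dimethyl-3,3a,4,5,8,8a-hexahydroazulen-6(7H)-one
Conditions: Burgess reagent (MeO2CN–SO2NEt3 inner salt), toluene, 60 °C
Reagents that add atoms: none
Why: Burgess dehydration of a tertiary alcohol by syn elimination; the 4α-sulfamate can reach only H3α and the methyl hydrogens because H5 lies on the β face, so the tetrasubstituted C4=C5 olefin is excluded and the more stable endocyclic C3=C4 olefin should prevail over the exocyclic methylene isomer.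

Step 11
Reactants: 15 (3aS,4S,7R,8aS)-7-isopropyl-1,4-dimethyl-3,3a,4,5,8,8a-hexahydroazulen-6(7H)-one
Product: 16 trimethyl{[(3aS,4R,7R,8aS)-7-isopropyl-1,4-dimethyl-3,3a,4,7,8,8a-hexahydroazulen-6-yl]oxy}silane
Conditions: LiN(i-Pr)2, THF, −78 °C; then Me3SiCl
Reagents that add atoms: chlorotrimethylsilane, C[Si](C)(C)Cl
Why: kinetic enolisation and O-silylation, in which the hindered amide base takes a proton from the C9 methylene rather than from the isopropyl-bearing methine C7 (as with menthone), so C7 is not touched and the enol double bond lies at C8=C9.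

Step 12
Reactants: 16 trimethyl{[(3aS,4R,7R,8aS)-7-isopropyl-1,4-dimethyl-3,3a,4,7,8,8a-hexahydroazulen-6-yl]oxy}silane
Product: 17 (3aR,7R,8aS)-7-isopropyl-1,4-dimethyl-3,7,8,8a-tetrahydroazulen-6(3aH)-one
Conditions: Pd(OAc)2 (1.1 equiv), MeCN, rt
Reagents that add atoms: none
Why: Saegusa–Ito oxidation, in which the palladium enolate at C9 loses its only β-hydrogen, H10, erasing the temporary C10 centre and giving the C9=C10 enone with the trans ring fusion (H1 α, H5 β) fixed.

Step 13
Reactants: 17 (3aR,7R,8aS)-7-isopropyl-1,4-dimethyl-3,7,8,8a-tetrahydroazulen-6(3aH)-one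
Product: 18 (3aR,6S,7R,8aS)-7-isopropyl-1,4-dimethyl-3,3a,6,7,8,8a-hexahydroazulen-6-ol
Conditions: LiBH(s-Bu)3, THF, −78 °C; then H2O
Reagents that add atoms: none
Why: 1,2-reduction of a β,β-disubstituted enone by a bulky trialkylborohydride, which should add to C8 from the α face, anti to the neighbouring 7β-isopropyl group (the sense of the menthone to neomenthol reduction), giving the 8β-alcohol cis to isopropyl.

Step 14
Reactants: 18 (3aR,6S,7R,8aS)-7-isopropyl-1,4-dimethyl-3,3a,6,7,8,8a-hexahydroazulen-6-ol
Product: 19 (3aR,4R,5S,6S,7R,8aS)-4,5-epoxy-7-isopropyl-1,4-dimethyl-3,3a,4,5,6,7,8,8a-octahydroazulen-6-ol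
Conditions: VO(acac)2 (5 mol %), t-BuOOH, CH2Cl2, 0 °C to rt
Reagents that add atoms: tert-butyl hydroperoxide, CC(C)(C)OO
Why: vanadium-catalysed hydroxyl-directed epoxidation of a cyclic allylic alcohol, which delivers oxygen syn to the 8β-hydroxyl (9β,10β-epoxide), as with cyclohept-2-enol, and leaves the isolated C3=C4 olefin untouched.

Step 15
Reactants: 19 (3aR,4R,5S,6S,7R,8aS)-4,5-epoxy-7-isopropyl-1,4-dimethyl-3,3a,4,5,6,7,8,8a-octahydroazulen-6-ol
Product: 20 (3aR,4S,6R,7R,8aS)-7-isopropyl-1,4-dimethyl-3,3a,4,5,6,7,8,8a-octahydroazulene-4,6-diol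
Conditions: LiAlH4, THF, 0 °C to rt; then H2O, aq. NaOH
Reagents that add atoms: none
Why: hydride opening of a trisubstituted epoxide by SN2 attack at the secondary carbon C9 (as in the reduction of 3,3-disubstituted 2,3-epoxy alcohols to 1,3-diols), which leaves the oxygen on C10 with retention and gives the 10β-hydroxy-10α-methyl carbinol.

Step 16
Reactants: 20 (3aR,4S,6R,7R,8aS)-7-isopropyl-1,4-dimethyl-3,3a,4,5,6,7,8,8a-octahydroazulene-4,6-diol; 21 3,4-dimethoxybenzoyl chloride
Product: 22 (3aR,4S,6R,7R,8aS)-4-hydroxy-7-isopropyl-1,4-dimethyl-3,3a,4,5,6,7,8,8a-octahydroazulen-6-yl 3,4-dimethoxybenzoate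
Conditions: Et3N, DMAP (cat.), CH2Cl2, 0 °C to rt
Reagents that add atoms: none
Why: DMAP-catalysed acylation, selective for the secondary C8 hydroxyl because the tertiary C10 hydroxyl does not react with an aroyl chloride under these conditions.

Step 17
Reactants: 22 (3aR,4S,6R,7R,8aS)-4-hydroxy-7-isopropyl-1,4-dimethyl-3,3a,4,5,6,7,8,8a-octahydroazulen-6-yl 3,4-dimethoxybenzoate
Product: 23 (1R,3R,4S,5S,7R,8R,10S)-3,4-epoxy-10-hydroxyguaian-8-yl 3,4-dimethoxybenzoate (target)
Conditions: D-fructose-derived ketone 1,2:4,5-di-O-isopropylidene-β-D-erythro-2,3-hexodiulo-2,6-pyranose (30 mol %), KHSO5 (as 2KHSO5·KHSO4·K2SO4), K2CO3, Bu4NHSO4 (cat.), MeCN/CH2(OMe)2/aq. Na2B4O7 buffer (pH 10.5), 0 °C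
Reagents that add atoms: potassium peroxymonosulfate, [K+].[O-]S(=O)(=O)OO
Why: Shi asymmetric epoxidation by a chiral dioxirane; the trans-fused framework biases neither face of the trisubstituted C3=C4 olefin strongly, so the catalyst chooses the face, and the spiro transition state that turns 1-phenylcyclohexene into its (R,R)-oxide corresponds here to the α face (3R,4S), while the ester and the tertiary alcohol tolerate the buffered medium.

**Compound list**

1 | thymol | Cc1ccc(C(C)C)c(O)c1 | starting material
2 | thymol methyl ether (2-methoxy-4-methyl-1-(propan-2-yl)benzene) | COc1cc(C)ccc1C(C)C | intermediate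
3 | 5-isopropyl-4-methoxy-2-methylbenzaldehyde | O=Cc1cc(C(C)C)c(OC)cc1C | intermediate
4 | malonic acid | OC(=O)CC(=O)O | starting material
5 | (E)-3-(5-isopropyl-4-methoxy-2-methylphenyl)prop-2-enoic acid | OC(=O)/C=C/c1cc(C(C)C)c(OC)cc1C | intermediate
6 | 3-(5-isopropyl-4-methoxy-2-methylphenyl)propanoic acid | OC(=O)CCc1cc(C(C)C)c(OC)cc1C | intermediate
7 | (trimethylsilyl)diazomethane | C[Si](C)(C)C=[N+]=[N-] | starting material
8 | 3-(5-isopropyl-4-methoxy-2-methylphenyl)propanoyl chloride | ClC(=O)CCc1cc(C(C)C)c(OC)cc1C | intermediate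
9 | 1-diazo-4-(5-isopropyl-4-methoxy-2-methylphenyl)butan-2-one | [N-]=[N+]=CC(=O)CCc1cc(C(C)C)c(OC)cc1C | intermediate
10 | norcaradiene valence isomer of 11 (cyclopropane C5–C1–C6, all-cis fused tricyclic dienyl ketone; 1S,5S,6S in guaiane numbering) | O=C1CC[C@]23C(C)=CC(OC)=C(C(C)C)[C@H]2[C@H]13 | intermediate
11 | (8aS)-7-isopropyl-6-methoxy-4-methyl-3,8a-dihydroazulen-1(2H)-one | O=C1CCC2=C(C)C=C(OC)C(C(C)C)=C[C@H]12 | intermediate
12 | (1R,8aS)-7-isopropyl-6-methoxy-1,4-dimethyl-1,2,3,8a-tetrahydroazulen-1-ol (4α-OH, 4β-CH3, H5 β) | C[C@@]1(O)CCC2=C(C)C=C(OC)C(C(C)C)=C[C@H]12 | intermediate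
13 | (1R,8aS)-1-hydroxy-7-isopropyl-1,4-dimethyl-2,3,5,8a-tetrahydroazulen-6(1H)-one | O=C1CC(C)=C2CC[C@@](C)(O)[C@H]2C=C1C(C)C | intermediate
14 | (1R,3aS,4S,7R,8aS)-1-hydroxy-7-isopropyl-1,4-dimethyloctahydroazulen-6(1H)-one (H1 α, H5 β, H7 α, H10 α) | O=C1C[C@H](C)[C@@H]2CC[C@@](C)(O)[C@H]2C[C@@H]1C(C)C | intermediate
15 | (3aS,4S,7R,8aS)-7-isopropyl-1,4-dimethyl-3,3a,4,5,8,8a-hexahydroazulen-6(7H)-one | O=C1C[C@H](C)[C@@H]2CC=C(C)[C@H]2C[C@@H]1C(C)C | intermediate
16 | trimethyl{[(3aS,4R,7R,8aS)-7-isopropyl-1,4-dimethyl-3,3a,4,7,8,8a-hexahydroazulen-6-yl]oxy}silane | C[Si](C)(C)OC1=C[C@H](C)[C@@H]2CC=C(C)[C@H]2C[C@@H]1C(C)C | intermediate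
17 | (3aR,7R,8aS)-7-isopropyl-1,4-dimethyl-3,7,8,8a-tetrahydroazulen-6(3aH)-one | O=C1C=C(C)[C@@H]2CC=C(C)[C@H]2C[C@@H]1C(C)C | intermediate
18 | (3aR,6S,7R,8aS)-7-isopropyl-1,4-dimethyl-3,3a,6,7,8,8a-hexahydroazulen-6-ol (8β-OH) | O[C@@H]1C=C(C)[C@@H]2CC=C(C)[C@H]2C[C@@H]1C(C)C | intermediate
19 | (3aR,4R,5S,6S,7R,8aS)-4,5-epoxy-7-isopropyl-1,4-dimethyl-3,3a,4,5,6,7,8,8a-octahydroazulen-6-ol (9β,10β-epoxide cis to 8β-OH) | O[C@@H]1[C@@H]2O[C@]2(C)[C@@H]3CC=C(C)[C@H]3C[C@@H]1C(C)C | intermediate
20 | (3aR,4S,6R,7R,8aS)-7-isopropyl-1,4-dimethyl-3,3a,4,5,6,7,8,8a-octahydroazulene-4,6-diol | O[C@@H]1C[C@](C)(O)[C@@H]2CC=C(C)[C@H]2C[C@@H]1C(C)C | intermediate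
21 | 3,4-dimethoxybenzoyl chloride | COc1ccc(C(=O)Cl)cc1OC | starting material
22 | (3aR,4S,6R,7R,8aS)-4-hydroxy-7-isopropyl-1,4-dimethyl-3,3a,4,5,6,7,8,8a-octahydroazulen-6-yl 3,4-dimethoxybenzoate | COc1ccc(C(=O)O[C@@H]2C[C@](C)(O)[C@@H]3CC=C(C)[C@H]3C[C@@H]2C(C)C)cc1OC | intermediate
23 | (1R,3R,4S,5S,7R,8R,10S)-3,4-epoxy-10-hydroxyguaian-8-yl 3,4-dimethoxybenzoate (1αH, 5βH, 3α,4α-epoxide, 7β-isopropyl, 8β-ester, 10β-OH) | COc1ccc(C(=O)O[C@@H]2C[C@](C)(O)[C@@H]3C[C@H]4O[C@@]4(C)[C@H]3C[C@@H]2C(C)C)cc1OC | target

**Step count and risks**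

Total step count: 17. Longest linear sequence: 17 steps (1 to 23).

Steps most likely to fail:

Step 6. The carbene may discriminate the two arene faces poorly for a terminal diazoketone, and 11 may lose its configuration by enolisation at C5 before it is trapped; aromatic C–H insertion to a 2-tetralone may also compete. Fallback: starting from 9, the cyclisation is run with the achiral divalent rhodium carboxylate Rh2(OAc)4, which gives 11 together with its mirror image, the (8aR)-azulenone F1. Methylcerium addition as in step 7 turns the pair into 12 and the (1S,8aR)-carbinol F2. Preparative chromatography on a chiral stationary phase separates the two, and the route is rejoined at 12.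

Step 9. The tetrasubstituted C1=C10 bond may be reduced too slowly, or may migrate into conjugation with the ketone before hydrogen is delivered, so that H1 no longer arrives on the α face. Fallback: starting from 13, only the enone bond C6=C7 is hydrogenated under hydroxyl direction with [Rh(nbd)(dppb)]BF4, a catalyst that leaves tetrasubstituted olefins alone, to give the β,γ-unsaturated hydroxy ketone F3. DBU in CH2Cl2 then moves C1=C10 into conjugation, protonating the γ-carbon C1 under equilibrium control, to give the conjugated hydroxy enone F4. Burgess dehydration of F4 as in step 10 gives 17, where the route is rejoined without steps 11 and 12. In this variant C1 and C7 are set by equilibration and not by delivery, so the trans ring fusion and the C7 configuration must be confirmed before going on.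

Step 17. The substrate may override the catalyst (mismatched pairing), giving poor facial selectivity at C3=C4. Fallback: starting from 22, the tertiary C10 hydroxyl is silylated (Me3SiOTf, 2,6-lutidine, CH2Cl2, −78 °C) to the 10-O-trimethylsilyl ether F5, whose axial 10β-silyloxy group lies over the β face of the cyclopentene and removes any hydrogen-bond guidance to that face. Epoxidation with m-CPBA/NaHCO3 in CH2Cl2 at 0 °C should then take place from the open α face to give the silylated epoxide F6. Tetrabutylammonium fluoride buffered with acetic acid removes the silyl group and gives 23.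

Further compounds
F1 | step 6 | (8aR)-7-isopropyl-6-methoxy-4-methyl-3,8a-dihydroazulen-1(2H)-one | O=C1CCC2=C(C)C=C(OC)C(C(C)C)=C[C@@H]12
F2 | step 6 | (1S,8aR)-7-isopropyl-6-methoxy-1,4-dimethyl-1,2,3,8a-tetrahydroazulen-1-ol | C[C@]1(O)CCC2=C(C)C=C(OC)C(C(C)C)=C[C@@H]12
F3 | step 9 | (1R,7R,8aS)-1-hydroxy-7-isopropyl-1,4-dimethyl-2,3,5,7,8,8a-hexahydroazulen-6(1H)-one | O=C1CC(C)=C2CC[C@@](C)(O)[C@H]2C[C@@H]1C(C)C
F4 | step 9 | (1R,3aR,7R,8aS)-1-hydroxy-7-isopropyl-1,4-dimethyl-2,3,3a,7,8,8a-hexahydroazulen-6(1H)-one | O=C1C=C(C)[C@@H]2CC[C@@](C)(O)[C@H]2C[C@@H]1C(C)C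
F5 | step 17 | (3aR,4S,6R,7R,8aS)-7-isopropyl-1,4-dimethyl-4-(trimethylsilyloxy)-3,3a,4,5,6,7,8,8a-octahydroazulen-6-yl 3,4-dimethoxybenzoate | COc1ccc(C(=O)O[C@@H]2C[C@](C)(O[Si](C)(C)C)[C@@H]3CC=C(C)[C@H]3C[C@@H]2C(C)C)cc1OC
F6 | step 17 | (1R,3R,4S,5S,7R,8R,10S)-3,4-epoxy-10-(trimethylsilyloxy)guaian-8-yl 3,4-dimethoxybenzoate | COc1ccc(C(=O)O[C@@H]2C[C@](C)(O[Si](C)(C)C)[C@@H]3C[C@H]4O[C@@]4(C)[C@H]3C[C@@H]2C(C)C)cc1OC
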